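If X.G is to form, X has to catch G, the form into which Q slowly turns, before G falls back to Q.

| flask | Q | X | temperature | time | remark |
|---|---|---|---|---|---|
| grey | 0.010 M (in portions, 5, over 15 min) | 10.0 mM | 25 °C | 25 min | first portion at the start, last at 15 min |
| teal | 0.010 M | 10.0 mM (fed, over 15 min) | 25 °C | 25 min | all else is in the flask from the start; the feed brings no volume worth counting |
| green | 0.010 M (fed, over 15 min) | 10.0 mM | 25 °C | 25 min | all else is in the flask from the start; the feed brings no volume worth counting |
| violet | 0.010 M (fed, over 15 min) | 10.0 mM |  | 25 min | the addition at 5 °C, then warmed to 25 °C; the feed brings no volume worth counting |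

    Q ⇌ G (K1 = 0.35, k1 = 0.12 /min, Ea1 = 88.0 kJ/mol, ΔH1 = −30.0 kJ/mol)
    X.G ⇌ E (K2 = 0.32, k2 = 0.35 /min, Ea2 = 93.0 kJ/mol, ΔH2 = −47.0 kJ/mol)
    X + G ⇌ J (K3 = 54 /M, k3 = 30 /M/min, Ea3 = 35.0 kJ/mol, ΔH3 = −7.00 kJ/mol)
    X + G → X.G (k4 = 32 /M/min, Ea4 = 45.0 kJ/mol)
    (constants at 25 °C)

- at 25 °C the constants are as listed, elsewhere as the activation energies and enthalpies make them

1. the flask that comes out highest in amount of X.G, in percent of the Q charged, or "all alike" when all lie within 1.5 percentage points (grey / teal / green / violet / all alike)
2. X.G at the end, in percent of the Q charged, grey
3. X.G at the end, in percent of the Q charged, teal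
4. X.G at the end, in percent of the Q charged, green
5. X.G at the end, in percent of the Q charged, violet

My reckoning uses two rates. The first is r, the relaxation rate of Q and G, forward plus back: 0.463 /min. Its inverse, 2.16 min, is taken as the time G needs to build up. The second is the capture rate of G by X, 0.320 /min at the full charge of X. At that charge they give 0.691 for ρ, the capture rate divided by the relaxation rate. With G steady, and J neglected as a reversible store, Q and G together fall with the pseudo-first-order constant k = f·ρ/(1+ρ), where f is the forward constant 0.12 /min.

The relaxation of X.G and E has a half-life of 0.480 min, shorter than the run, so X.G is taken to hold 75.8% of the product, X.G and E together.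

Let P be X.G and E together as a share of the Q charged, and t the clock, which is the run less the mean arrival of Q and less the build-up. Grey and green have the mean arrival 7.50 min. Violet's cold feed is counted as idle, so its clock starts at the warming. In teal, X has been fed, on average over the run, to 0.700 of its charge, a; elsewhere a is 1. The mean X, at which ρ is reckoned, is a times its charge, less P times the Q charge over 2. The first round guesses P = 0.5, and its answer goes back in for the second.

| flask | t | P, first round | P, second round | X.G |
|---|---|---|---|---|
| grey | 15.3 min | 46.7% | 47.1% | 35.7% |
| green | 15.3 min | 46.7% | 47.1% | 35.7% |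
| teal | 22.8 min | 47.8% | 48.4% | 36.7% |
| violet | 7.84 min | 27.5% | 29.6% | 22.4% |

My highest flask is teal.

The forecast also names teal, with grey 32.8%, teal 36%, green 32.5% and violet 23%; it ties grey to green by the “same mean addition time as green”.

The flasks give teal as highest: grey 33.8%, teal 37.4%, green 34.0%, violet 23.9%. At 25.0 min teal still holds 38.2% of the Q charged, and at 250 min its X.G stands at 71.7%. A neighbour of teal holds 0.017 M of X. Its first round gives P = 66.0%, so the mean X is 8.60 mM and ρ is 0.594. Then P = 64.0%, and X.G is 48.5%. That flask gives 49.0%.

The numbers of this flask are invented, and the outcome is calculated.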